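**Plan**

1. Ring labels: A = the 3,4-dihydroxy-5-aryloxyphenyl ring (C-1 carries the ethano bridge), B = the para-phenylene at the carbinol, C = the 2-aryloxy-3-hydroxybenzyl ring, D = the meta-phenylene.
2. Retrosynthetic cuts, in order: (i) the ring A C-1–CH2 bond of the A/D ethano bridge, which opens the 18-membered ring; (ii) the carbinol-carbon–CH2 bond of the B/C bridge, made as the C=C of an enamine and hence a deoxybenzoin; (iii) the two diaryl ether C–O bonds (A–O–B, C–O–D).
3. Enabling feature: the saturated CH2–CH2 bridge between rings A and D is one hydroboration away from a vinyl group on ring D, and ring A C-1 (para to O-4, between two ring hydrogens) can carry bromine from the first starting material. The macrocycle can therefore close by an intramolecular sp3–sp2 coupling of a flexible, fully reduced seco-chain.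
4. Forward order: ring A phenol, then the A–O–B ether by SNAr, then an α-anilinophosphonate; separately the C–O–D ether by SNAr; the halves are joined by aminophosphonate olefination and hydrolysis to the open-chain aryl benzyl ketone; then reduction, ring closure and debenzylation.
5. Stereochemistry: the single carbinol centre is (S) (CIP order OH > ring B aryl > CH2 > H). It is set by Noyori transfer hydrogenation of the open-chain ketone with the (S,S)-TsDPEN–Ru catalyst before ring closure and is not touched afterwards.

Key step: step 10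

**Route**

Step 1
Reactants: 1 5-bromo-2-hydroxy-3-methoxybenzaldehyde
Product: 2 5-bromo-2,3-dihydroxybenzaldehyde
Conditions: BBr3, CH2Cl2, −78 °C to rt; H2O
Reagents that add atoms: none
Why: Lewis acid demethylation of the aryl methyl ether, assisted by the neighbouring phenol through a cyclic borate, should leave the aldehyde and the aryl bromide intact.

Step 2
Reactants: 2 5-bromo-2,3-dihydroxybenzaldehyde
Product: 3 2,3-bis(benzyloxy)-5-bromobenzaldehyde
Conditions: BnBr, K2CO3, DMF, 60 °C
Reagents that add atoms: benzyl bromide, BrCc1ccccc1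
Why: Double Williamson etherification of the catechol installs benzyl ethers that should withstand every later step and leave together at the end.

Step 3
Reactants: 3 2,3-bis(benzyloxy)-5-bromobenzaldehyde
Product: 5 2,3-bis(benzyloxy)-5-bromophenol, via aryl formate 4 (not isolated)
Conditions: mCPBA, CH2Cl2, rt; then K2CO3 (cat.), MeOH, rt
Reagents that add atoms: 3-chloroperoxybenzoic acid (mCPBA), OOC(=O)c1cccc(Cl)c1
Why: In this Baeyer–Villiger (Dakin-type) oxidation the electron-rich, ortho-alkoxylated aryl group should migrate in preference to hydrogen to give the aryl formate, which mild methanolysis converts into the phenol.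

Step 4
Reactants: 5 2,3-bis(benzyloxy)-5-bromophenol; 6 4-fluorobenzaldehyde
Product: 7 4-[2,3-bis(benzyloxy)-5-bromophenoxy]benzaldehyde
Conditions: K2CO3, DMF, 110 °C
Reagents that add atoms: none
Why: Nucleophilic aromatic substitution (SNAr) should occur only at the C–F bond activated by the para-formyl group, since the unactivated ring A C–Br bond cannot react.

Step 5
Reactants: 7 4-[2,3-bis(benzyloxy)-5-bromophenoxy]benzaldehyde
Product: 9 diphenyl [{4-[2,3-bis(benzyloxy)-5-bromophenoxy]phenyl}(phenylamino)methyl]phosphonate (racemic), via N-phenyl imine 8 (not isolated)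
Conditions: PhNH2, (PhO)2P(O)H, i-PrOH, rt
Reagents that add atoms: aniline, Nc1ccccc1; diphenyl phosphite, O=[PH](Oc1ccccc1)Oc1ccccc1
Why: The Kabachnik–Fields reaction (imine formation, then Pudovik addition of the P–H bond) turns the ring B aldehyde carbon into an acyl-anion equivalent; its racemic stereocentre is erased in step 8.

Step 6
Reactants: 10 2-fluoro-3-hydroxybenzaldehyde
Product: 11 3-(benzyloxy)-2-fluorobenzaldehyde
Conditions: BnBr, K2CO3, DMF, rt
Reagents that add atoms: benzyl bromide, BrCc1ccccc1
Why: Williamson etherification protects the ring C phenol in the same way as the ring A hydroxyls, so that one final operation frees all three.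

Step 7
Reactants: 11 3-(benzyloxy)-2-fluorobenzaldehyde; 12 3-ethenylphenol (3-vinylphenol)
Product: 13 3-(benzyloxy)-2-(3-ethenylphenoxy)benzaldehyde
Conditions: Cs2CO3, DMSO, 90–100 °C, BHT (cat.), N2
Reagents that add atoms: none
Why: SNAr at the fluorine activated by the ortho-formyl group should form the C–O–D diaryl ether, with the radical inhibitor guarding the styrene against thermal polymerization.

Step 8
Reactants: 9 diphenyl [{4-[2,3-bis(benzyloxy)-5-bromophenoxy]phenyl}(phenylamino)methyl]phosphonate; 13 3-(benzyloxy)-2-(3-ethenylphenoxy)benzaldehyde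
Product: 15 1-{4-[2,3-bis(benzyloxy)-5-bromophenoxy]phenyl}-2-[3-(benzyloxy)-2-(3-ethenylphenoxy)phenyl]ethan-1-one, via N-phenyl enamine 14 (not isolated)
Conditions: Cs2CO3, THF/i-PrOH, rt; then 3 M HCl, rt
Reagents that add atoms: water, O
Why: Horner–Wadsworth–Emmons-type olefination of the α-aminophosphonate carbanion with aldehyde 13 should give the enamine, whose acid hydrolysis delivers the aryl benzyl ketone with the carbonyl on the ring B side; bromide, styrene and benzyl ethers are inert to both stages.

Step 9
Reactants: 15 1-{4-[2,3-bis(benzyloxy)-5-bromophenoxy]phenyl}-2-[3-(benzyloxy)-2-(3-ethenylphenoxy)phenyl]ethan-1-one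
Product: 16 (1S)-1-{4-[2,3-bis(benzyloxy)-5-bromophenoxy]phenyl}-2-[3-(benzyloxy)-2-(3-ethenylphenoxy)phenyl]ethan-1-ol
Conditions: RuCl[(S,S)-TsDPEN](p-cymene) (2 mol%), HCO2H/Et3N (5:2), CH2Cl2, 30 °C
Reagents that add atoms: none
Why: In the Noyori asymmetric transfer hydrogenation the outer-sphere Ru–H/N–H transition state holds the ring B aryl group by a CH/π contact with the cymene ligand, so the (S,S)-catalyst should deliver the (S)-alcohol as it does with acetophenone, leaving C=C, C–Br and benzyl ethers untouched.

Step 10
Reactants: 16 (1S)-1-{4-[2,3-bis(benzyloxy)-5-bromophenoxy]phenyl}-2-[3-(benzyloxy)-2-(3-ethenylphenoxy)phenyl]ethan-1-ol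
Product: 18 tri-O-benzyl macrocycle (the target with its three phenolic hydroxyls as benzyl ethers and the free (S)-carbinol), via bis(9-BBN) adduct 17 (not isolated)
Conditions: 9-BBN dimer (1.5 equiv), THF, 0 °C to rt; then syringe-pump addition into Pd(OAc)2 (10 mol%), SPhos (20 mol%), aq. K3PO4, THF, 65 °C, ca. 2 mM
Reagents that add atoms: none
Why: 9-BBN should add anti-Markovnikov to the ring D vinyl group (boron on the terminal carbon) and merely borinate the free carbinol; Pd(0)/SPhos then inserts into the ring A C-1–Br bond, base-assisted transmetalation moves the primary alkyl group from boron to palladium, and reductive elimination forms the ring A C-1–CH2 bond. The closest known reaction type is the one-pot hydroboration/B-alkyl Suzuki–Miyaura macrocyclization used to close carbocyclic and cyclophane macrocycles. One ring is closed, the 18-membered macrocycle, by an end-to-end closure of the seco-chain through intramolecular transmetalation and C(sp2)–C(sp3) reductive elimination. No new stereocentre arises, and the remote (S)-carbinol should be returned unchanged when the aqueous base cleaves its O–B bond. The step needs regioselective hydroboration, secured by the bulk of 9-BBN on a monosubstituted styrene; chemoselectivity, secured because 16 holds a single C–Br bond beside inert benzyl and diaryl ethers; and ring closure over oligomerization, secured by slow addition at about 2 mM and by the two diaryl ether hinges and the sp3 carbinol bridge that let the chain ends meet.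

Step 11
Reactants: 18 tri-O-benzyl macrocycle
Product: 19 CNP0356934.1 (target)
Conditions: H2 (1 atm), 10% Pd/C, EtOAc/MeOH, rt
Reagents that add atoms: none
Why: Catalytic hydrogenolysis of aryl benzyl ethers is much faster under neutral conditions than C–O hydrogenolysis of a free secondary benzylic alcohol, so the three phenols should be released with the (S)-carbinol intact if the reaction is stopped after three equivalents of hydrogen.

**Compound list**

1 | 5-bromo-2-hydroxy-3-methoxybenzaldehyde | COc1cc(Br)cc(C=O)c1O | starting material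
2 | 5-bromo-2,3-dihydroxybenzaldehyde | O=Cc1cc(Br)cc(O)c1O | intermediate
3 | 2,3-bis(benzyloxy)-5-bromobenzaldehyde | O=Cc1cc(Br)cc(OCc2ccccc2)c1OCc1ccccc1 | intermediate
4 | 2,3-bis(benzyloxy)-5-bromophenyl formate | O=COc1cc(Br)cc(OCc2ccccc2)c1OCc1ccccc1 | intermediate (not isolated)
5 | 2,3-bis(benzyloxy)-5-bromophenol | Oc1cc(Br)cc(OCc2ccccc2)c1OCc1ccccc1 | intermediate
6 | 4-fluorobenzaldehyde | O=Cc1ccc(F)cc1 | starting material
7 | 4-[2,3-bis(benzyloxy)-5-bromophenoxy]benzaldehyde | O=Cc1ccc(Oc2cc(Br)cc(OCc3ccccc3)c2OCc2ccccc2)cc1 | intermediate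
8 | (E)-N-phenyl imine of 7 | c1ccccc1/N=C/c1ccc(Oc2cc(Br)cc(OCc3ccccc3)c2OCc2ccccc2)cc1 | intermediate (not isolated)
9 | diphenyl [{4-[2,3-bis(benzyloxy)-5-bromophenoxy]phenyl}(phenylamino)methyl]phosphonate, racemic | O=P(Oc1ccccc1)(Oc1ccccc1)C(Nc1ccccc1)c1ccc(Oc2cc(Br)cc(OCc3ccccc3)c2OCc2ccccc2)cc1 | intermediate
10 | 2-fluoro-3-hydroxybenzaldehyde | O=Cc1cccc(O)c1F | starting material
11 | 3-(benzyloxy)-2-fluorobenzaldehyde | O=Cc1cccc(OCc2ccccc2)c1F | intermediate
12 | 3-ethenylphenol (3-vinylphenol) | C=Cc1cccc(O)c1 | starting material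
13 | 3-(benzyloxy)-2-(3-ethenylphenoxy)benzaldehyde | O=Cc1cccc(OCc2ccccc2)c1Oc1cccc(C=C)c1 | intermediate
14 | N-phenyl enamine from 9 and 13 (E/Z mixture, in equilibrium with the ketimine tautomer) | C=Cc1cccc(Oc2c(OCc3ccccc3)cccc2C=C(Nc2ccccc2)c2ccc(Oc3cc(Br)cc(OCc4ccccc4)c3OCc3ccccc3)cc2)c1 | intermediate (not isolated)
15 | 1-{4-[2,3-bis(benzyloxy)-5-bromophenoxy]phenyl}-2-[3-(benzyloxy)-2-(3-ethenylphenoxy)phenyl]ethan-1-one | O=C(Cc1cccc(OCc2ccccc2)c1Oc1cccc(C=C)c1)c1ccc(Oc2cc(Br)cc(OCc3ccccc3)c2OCc2ccccc2)cc1 | intermediate
16 | (1S)-1-{4-[2,3-bis(benzyloxy)-5-bromophenoxy]phenyl}-2-[3-(benzyloxy)-2-(3-ethenylphenoxy)phenyl]ethan-1-ol | O[C@@H](Cc1cccc(OCc2ccccc2)c1Oc1cccc(C=C)c1)c1ccc(Oc2cc(Br)cc(OCc3ccccc3)c2OCc2ccccc2)cc1 | intermediate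
17 | bis(9-BBN) adduct of 16 (O-borinate of the (S)-carbinol, primary B-alkyl borane on the ring D side chain) | B1(C2CCCC1CCC2)O[C@@H](Cc1cccc(OCc2ccccc2)c1Oc1cccc(CCB2C3CCCC2CCC3)c1)c1ccc(Oc2cc(Br)cc(OCc3ccccc3)c2OCc2ccccc2)cc1 | intermediate (not isolated)
18 | tri-O-benzyl macrocycle, (S)-carbinol free | O(Cc1ccccc1)c1cc2cc(c1OCc1ccccc1)Oc1ccc(cc1)[C@@H](O)Cc1cccc(OCc3ccccc3)c1Oc1cccc(c1)CC2 | intermediate
19 | CNP0356934.1 | Oc1cc2cc(c1O)Oc1ccc(cc1)[C@@H](O)Cc1cccc(O)c1Oc1cccc(c1)CC2 | target

**Totals and risks**

Total step count: 11. Longest linear sequence: 9 steps (steps 1–5 and 8–11).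

Steps most likely to fail:

Step 10. Intermolecular coupling (oligomerization) may outrun ring closure, or oxidative addition into the electron-rich ring A bromide may be slow enough for the alkylborane to be lost by protodeboronation. The fallback sets out from 16 and forms the same aryl–carbon bond by an intramolecular Mizoroki–Heck reaction (Pd(OAc)2, P(o-tol)3, K2CO3, DMF, 100 °C, high dilution). This should give the tri-O-benzyl macrocyclic (E)-stilbene F1. Hydrogenation over Pd/C in EtOAc/MeOH then saturates the alkene and removes the three benzyl groups in one operation, so the fallback returns to the route at 19.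

Step 7. Displacement of the fluorine flanked by the formyl and benzyloxy groups may need temperatures at which the vinylphenol polymerizes. The fallback sets out from 11 and uses 3-bromophenol, which holds no polymerizable group, in the same SNAr (Cs2CO3, DMSO, 110 °C) to give 3-(benzyloxy)-2-(3-bromophenoxy)benzaldehyde F2. Suzuki–Miyaura vinylation with potassium vinyltrifluoroborate (PdCl2(dppf), Cs2CO3, THF/H2O, 80 °C) then installs the vinyl group, and the fallback returns at 13.

Step 11. Hydrogenolysis of the benzylic C–OH bond may accompany cleavage of the benzyl ethers and remove the stereocentre. The fallback sets out from 18. Dess–Martin oxidation gives the tri-O-benzyl macrocyclic ketone F3. Non-reductive debenzylation with BCl3 and pentamethylbenzene (CH2Cl2, −78 °C) gives the macrocyclic triphenol ketone F4. Transfer hydrogenation with RuCl[(S,S)-TsDPEN](p-cymene) in HCO2H/Et3N then sets the (S)-carbinol as the last event, and the fallback returns at 19.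

Further compounds
F1 | step 10 | tri-O-benzyl macrocyclic (E)-stilbene, (S)-carbinol | O1c2cccc(c2)/C=C/c2cc(OCc3ccccc3)c(OCc3ccccc3)c(c2)Oc2ccc(cc2)[C@@H](O)Cc2cccc(OCc3ccccc3)c21
F2 | step 7 | 3-(benzyloxy)-2-(3-bromophenoxy)benzaldehyde | O=Cc1cccc(OCc2ccccc2)c1Oc1cccc(Br)c1
F3 | step 11 | tri-O-benzyl macrocyclic ketone | O(Cc1ccccc1)c1cc2cc(c1OCc1ccccc1)Oc1ccc(cc1)C(=O)Cc1cccc(OCc3ccccc3)c1Oc1cccc(c1)CC2
F4 | step 11 | macrocyclic triphenol ketone | Oc1cc2cc(c1O)Oc1ccc(cc1)C(=O)Cc1cccc(O)c1Oc1cccc(c1)CC2
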